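**Retrosynthetic overview**
1. Feature: the 2,2-dimethyl-2H-pyran is fused linearly to ring B. C4 is bonded to C4a, the carbon para to the C7–OH, and C8 (between C8a–O1 and C7–OH) keeps its hydrogen, although C8 is where a 4-acylresorcinol ether closes by itself.
2. Endgame: cleave the ring-A O–Si bond and turn C8–I into C8–H. The iodine is no part of the target and only closes off C8.
3. Key disconnection C4–C4a: 6-endo π-acid hydroarylation of the 1,1-dimethylpropargyl ether of a 3-iodo-2,4-dihydroxybenzophenone. The pyran is the only ring made; rings A and B are bought as benzenes.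
4. O1–C2 comes from copper-catalysed propargylation of the non-chelated 4-OH. The carbonyl–ring A bond comes from an aryl Grignard plus a 3-iodoaldehyde, then oxidation. Friedel–Crafts acylation is avoided: an ortho-prenyl acylium ion would close onto its own alkene (indanone), and Lewis acids shift the iodine of iodoresorcinols.
5. Fragments: ring A from 1,3-dibromobenzene (C2 lithiation/prenylation, one Br → OH → OTIPS); ring B from 2,4-dihydroxybenzaldehyde (C3 iodination, bis-MOM).

Key step: step 10

Remark on the chemistry: the target SMILES holds no stereocentre and no stereogenic double bond, so the compound is achiral and needs no enantiocontrol. The carbinol carbon of 14 forms racemic and is erased in step 7.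

**Step 1**
Reactants: 1 1,3-dibromobenzene; 2 prenyl bromide (1-bromo-3-methylbut-2-ene)
Product: 5 1,3-dibromo-2-(3-methylbut-2-en-1-yl)benzene, via 2,6-dibromophenyllithium 3 (not isolated), via 2,6-dibromophenylcopper 4 (not isolated)
Conditions: LDA (commercial solution, 1.05 equiv), THF, −78 °C; CuBr·SMe2 (1.0 equiv), −78 °C; 2 (1.2 equiv), −78 → 0 °C
Reagents that add atoms: LDA, [Li]N(C(C)C)C(C)C (lithium, only in 3); copper(I) bromide–dimethyl sulfide, Br[Cu].CSC (copper, only in 4)
Why: Directed ortho-lithiation removes the most acidic C2–H between the two bromines without Br/Li exchange, transmetalation to copper prevents aryne formation on warming, and the hindered arylcopper should take prenyl bromide at its primary carbon (SN2-type allylic substitution).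

**Step 2**
Reactants: 5 1,3-dibromo-2-(3-methylbut-2-en-1-yl)benzene
Product: 8 3-bromo-2-(3-methylbut-2-en-1-yl)phenol, via aryllithium 6 (not isolated), via lithium aryltrimethoxyborate 7 (not isolated)
Conditions: n-BuLi (1.05 equiv), THF, −78 °C; B(OMe)3, −78 °C → rt; aq NaOH, 30% H2O2, 0 °C → rt
Reagents that add atoms: n-butyllithium, [Li]CCCC (lithium, only in 6 and 7); trimethyl borate, COB(OC)OC (only in 7); hydrogen peroxide, OO (phenol oxygen of 8)
Why: Bromine–lithium exchange at one of two equivalent bromines, borylation and alkaline peroxide oxidation (1,2-aryl shift from boron to oxygen) is the standard ArBr → ArOH sequence, and basic H2O2 leaves an unactivated trisubstituted alkene alone.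

**Step 3**
Reactants: 8 3-bromo-2-(3-methylbut-2-en-1-yl)phenol
Product: 9 [3-bromo-2-(3-methylbut-2-en-1-yl)phenoxy]triisopropylsilane
Conditions: TIPSCl, imidazole, DMF, rt
Reagents that add atoms: triisopropylsilyl chloride, CC(C)[Si](Cl)(C(C)C)C(C)C
Why: Standard phenol silylation; TIPS replaces an ester because ring A must next become a Grignard reagent, and this bulky aryl silyl ether should outlast dilute acid, DBU, gold and palladium yet leave with fluoride, so the ortho-prenylphenol never meets acid.

**Step 4**
Reactants: 10 2,4-dihydroxybenzaldehyde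
Product: 11 2,4-dihydroxy-3-iodobenzaldehyde
Conditions: I2 (0.4 equiv), HIO3 (0.2 equiv), EtOH–H2O, 35 °C
Reagents that add atoms: iodine, II; iodic acid, OI(=O)=O
Why: In this oxidative electrophilic aromatic iodination the iodic acid consumes iodide, so the reaction cannot equilibrate, and a chelated 4-acylresorcinol should react at C3 between its two oxygens, with exactly one equivalent of electrophilic iodine limiting di-iodination.

**Step 5**
Reactants: 11 2,4-dihydroxy-3-iodobenzaldehyde
Product: 12 3-iodo-2,4-bis(methoxymethoxy)benzaldehyde
Conditions: NaH (2.4 equiv), MOMCl (2.6 equiv), DMF, 0 °C → rt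
Reagents that add atoms: chloromethyl methyl ether, COCCl
Why: Williamson-type O-alkylation of both phenoxides with the very reactive MOMCl; full deprotonation breaks the hydrogen bond of the hindered 2-OH and removes every acidic proton before the organometallic step.

**Step 6**
Reactants: 9 [3-bromo-2-(3-methylbut-2-en-1-yl)phenoxy]triisopropylsilane; 12 3-iodo-2,4-bis(methoxymethoxy)benzaldehyde
Product: 14 (±)-[3-iodo-2,4-bis(methoxymethoxy)phenyl][2-(3-methylbut-2-en-1-yl)-3-(triisopropylsilyloxy)phenyl]methanol, via arylmagnesium bromide 13 (not isolated)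
Conditions: 9, Mg turnings, THF, reflux; added slowly to 12, THF, −78 → −20 °C; aq NH4Cl
Reagents that add atoms: magnesium, [Mg] (only in 13)
Why: Grignard 1,2-addition to an aromatic aldehyde should outrun aryl–aryl iodine–magnesium exchange at low temperature, since inverse addition keeps the reagent scarce and the ortho-OMOM chelates magnesium, and the new carbinol stereocentre forms racemic and is removed in step 7.

**Step 7**
Reactants: 14 the racemic diaryl carbinol
Product: 15 [3-iodo-2,4-bis(methoxymethoxy)phenyl][2-(3-methylbut-2-en-1-yl)-3-(triisopropylsilyloxy)phenyl]methanone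
Conditions: Dess–Martin periodinane (1.3 equiv), CH2Cl2, 0 °C → rt
Reagents that add atoms: none
Why: Dess–Martin oxidation of a secondary diaryl carbinol runs under nearly neutral conditions that leave the alkene, aryl iodide, acetals and silyl ether untouched.

**Step 8**
Reactants: 15 the bis-MOM benzophenone
Product: 16 (2,4-dihydroxy-3-iodophenyl)[2-(3-methylbut-2-en-1-yl)-3-(triisopropylsilyloxy)phenyl]methanone
Conditions: HCl (ca. 0.5 M), MeOH–THF, 45 °C
Reagents that add atoms: none
Why: Acid-catalysed acetal exchange (methanolysis) cleaves both aryl MOM ethers, while the aryl TIPS ether is stable to dilute methanolic HCl and keeps the ring-A oxygen from adding to the prenyl group.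

**Step 9**
Reactants: 16 the 2,4-dihydroxy-3-iodobenzophenone; 17 2-methylbut-3-yn-2-ol
Product: 19 [2-hydroxy-3-iodo-4-(2-methylbut-3-yn-2-yloxy)phenyl][2-(3-methylbut-2-en-1-yl)-3-(triisopropylsilyloxy)phenyl]methanone, via 2-methylbut-3-yn-2-yl trifluoroacetate 18 (not isolated)
Conditions: 17, (CF3CO)2O, DBU, MeCN, −5 °C; then 16, DBU, CuCl2·2H2O (1 mol%), MeCN, −5 → 0 °C
Reagents that add atoms: trifluoroacetic anhydride, O=C(OC(=O)C(F)(F)F)C(F)(F)F (only in 18)
Why: In this copper-catalysed propargylic substitution the copper acetylide of 18 ionises to a copper allenylidene, which the acidic 4-phenoxide captures at its tertiary carbon in an SN1-like step that tolerates the ortho iodine, while the 2-OH stays hydrogen-bonded to the ketone and shielded by iodine.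

**Step 10**
Reactants: 19 the 3-iodo-4-(1,1-dimethylpropargyloxy)-2-hydroxybenzophenone
Product: 20 (7-hydroxy-8-iodo-2,2-dimethyl-2H-chromen-6-yl)[2-(3-methylbut-2-en-1-yl)-3-(triisopropylsilyloxy)phenyl]methanone
Conditions: Ph3PAuNTf2 (4 mol%), dry 1,2-dichloroethane, 4 Å MS, rt → 50 °C
Reagents that add atoms: none
Why: Cationic gold(I) binds the terminal alkyne, the ring-B carbon ortho to the ether oxygen and para to the chelated hydroxyl (benzophenone C5, future C4a) attacks the terminal alkyne carbon (future C4) in a Friedel–Crafts manner, and rearomatisation followed by protodeauration of the vinylgold leaves the C3=C4 double bond. The closest known reaction type is the gold(I)- or platinum-catalysed intramolecular hydroarylation of aryl propargyl ethers to 2H-chromenes, which is established for 1,1-dimethylpropargyl ethers. The pyran, the only ring closed, forms in the 6-endo-dig mode, because attack at the internal carbon would give a strained 3-methylene-2,3-dihydrobenzofuran, and the gem-dimethyl group together with the bulk of the neighbouring iodine turns the alkyne arm towards the free ortho C–H. No stereocentre is created. The selectivity needed is linear against angular fusion, and it is secured because the intrinsically more nucleophilic carbon between the two oxygens carries iodine, which leaves a single ortho C–H that is also meta to the deactivating carbonyl. The remote prenyl alkene, the aryl iodide (inert to gold(I)), the TIPS ether and the hydrogen-bonded phenol should be spectators, and dry solvent with sieves suppresses alkyne hydration.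

**Step 11**
Reactants: 20 the 8-iodochromene
Product: 21 (7-hydroxy-2,2-dimethyl-2H-chromen-6-yl)[2-(3-methylbut-2-en-1-yl)-3-(triisopropylsilyloxy)phenyl]methanone
Conditions: Pd(OAc)2 (5 mol%), PPh3 (20 mol%), HCO2H, Et3N, DMF, 60 °C
Reagents that add atoms: none
Why: Palladium-catalysed transfer hydrodehalogenation (oxidative addition into C8–I, formate exchange, decarboxylation to Ar–Pd–H, reductive elimination) has the aryl iodide as its only entry point, the trisubstituted and cyclic alkenes are poor partners for phosphine-ligated palladium, and any early loss of TIPS would only anticipate step 12.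

**Step 12**
Reactants: 21 3'-O-TIPS cudraphenone A
Product: 22 cudraphenone A, (7-hydroxy-2,2-dimethyl-2H-chromen-6-yl)[3-hydroxy-2-(3-methylbut-2-en-1-yl)phenyl]methanone
Conditions: TBAF, AcOH (1:1), THF, 0 °C
Reagents that add atoms: none
Why: Fluoride-induced desilylation is driven by the Si–F bond, and the acetic acid buffer keeps the medium near neutral so that neither the ortho-prenylphenol nor the chromene meets acid or strong base.

**Compound list**
1 | 1,3-dibromobenzene | Brc1cccc(Br)c1 | starting material
2 | prenyl bromide | CC(C)=CCBr | starting material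
3 | 2,6-dibromophenyllithium | [Li]c1c(Br)cccc1Br | intermediate
4 | 2,6-dibromophenylcopper | [Cu]c1c(Br)cccc1Br | intermediate
5 | 1,3-dibromo-2-(3-methylbut-2-en-1-yl)benzene | CC(C)=CCc1c(Br)cccc1Br | intermediate
6 | [3-bromo-2-(3-methylbut-2-en-1-yl)phenyl]lithium | CC(C)=CCc1c(Br)cccc1[Li] | intermediate
7 | lithium [3-bromo-2-(3-methylbut-2-en-1-yl)phenyl]trimethoxyborate | [Li+].CO[B-](OC)(OC)c1cccc(Br)c1CC=C(C)C | intermediate
8 | 3-bromo-2-(3-methylbut-2-en-1-yl)phenol | CC(C)=CCc1c(O)cccc1Br | intermediate
9 | [3-bromo-2-(3-methylbut-2-en-1-yl)phenoxy]triisopropylsilane | CC(C)=CCc1c(O[Si](C(C)C)(C(C)C)C(C)C)cccc1Br | intermediate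
10 | 2,4-dihydroxybenzaldehyde | O=Cc1ccc(O)cc1O | starting material
11 | 2,4-dihydroxy-3-iodobenzaldehyde | O=Cc1ccc(O)c(I)c1O | intermediate
12 | 3-iodo-2,4-bis(methoxymethoxy)benzaldehyde | O=Cc1ccc(OCOC)c(I)c1OCOC | intermediate
13 | [2-(3-methylbut-2-en-1-yl)-3-(triisopropylsilyloxy)phenyl]magnesium bromide | CC(C)=CCc1c(O[Si](C(C)C)(C(C)C)C(C)C)cccc1[Mg]Br | intermediate
14 | (±)-[3-iodo-2,4-bis(methoxymethoxy)phenyl][2-(3-methylbut-2-en-1-yl)-3-(triisopropylsilyloxy)phenyl]methanol (racemic) | CC(C)=CCc1c(O[Si](C(C)C)(C(C)C)C(C)C)cccc1C(O)c1ccc(OCOC)c(I)c1OCOC | intermediate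
15 | [3-iodo-2,4-bis(methoxymethoxy)phenyl][2-(3-methylbut-2-en-1-yl)-3-(triisopropylsilyloxy)phenyl]methanone | CC(C)=CCc1c(O[Si](C(C)C)(C(C)C)C(C)C)cccc1C(=O)c1ccc(OCOC)c(I)c1OCOC | intermediate
16 | (2,4-dihydroxy-3-iodophenyl)[2-(3-methylbut-2-en-1-yl)-3-(triisopropylsilyloxy)phenyl]methanone | CC(C)=CCc1c(O[Si](C(C)C)(C(C)C)C(C)C)cccc1C(=O)c1ccc(O)c(I)c1O | intermediate
17 | 2-methylbut-3-yn-2-ol | CC(C)(O)C#C | starting material
18 | 2-methylbut-3-yn-2-yl trifluoroacetate | C#CC(C)(C)OC(=O)C(F)(F)F | intermediate
19 | [2-hydroxy-3-iodo-4-(2-methylbut-3-yn-2-yloxy)phenyl][2-(3-methylbut-2-en-1-yl)-3-(triisopropylsilyloxy)phenyl]methanone (key-step precursor) | CC(C)=CCc1c(O[Si](C(C)C)(C(C)C)C(C)C)cccc1C(=O)c1ccc(OC(C)(C)C#C)c(I)c1O | intermediate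
20 | (7-hydroxy-8-iodo-2,2-dimethyl-2H-chromen-6-yl)[2-(3-methylbut-2-en-1-yl)-3-(triisopropylsilyloxy)phenyl]methanone (key-step product) | CC(C)=CCc1c(O[Si](C(C)C)(C(C)C)C(C)C)cccc1C(=O)c1cc2c(c(I)c1O)OC(C)(C)C=C2 | intermediate
21 | (7-hydroxy-2,2-dimethyl-2H-chromen-6-yl)[2-(3-methylbut-2-en-1-yl)-3-(triisopropylsilyloxy)phenyl]methanone | CC(C)=CCc1c(O[Si](C(C)C)(C(C)C)C(C)C)cccc1C(=O)c1cc2c(cc1O)OC(C)(C)C=C2 | intermediate
22 | cudraphenone A (achiral) | CC(C)=CCc1c(O)cccc1C(=O)c1cc2c(cc1O)OC(C)(C)C=C2 | target

**Step count**
Total steps: 12. Longest linear sequence: 10 (steps 1–3, then 6–12). The ring-B branch (steps 4–5) joins at step 6.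

**Steps most likely to fail**

Step 10. The aroyl group and the iodine lower the nucleophilicity of ring B, so the cyclisation may be slow. Ionisation of the tertiary propargylic C–O bond, alkyne hydration, or ipso attack at the iodinated carbon with iodine transfer could then compete. The fallback sets out from 16 and comes back at 20, bypassing the ether. 16 is heated with 3-methylbut-2-enal (CC(C)=CC=O) and catalytic ethylenediammonium diacetate in toluene at reflux with removal of water. Knoevenagel-type attack by the only free carbon ortho to the 4-OH and loss of water should give the ortho-quinone methide F1 (not isolated). Its oxa-6π electrocyclisation closes the pyran to 20, and the iodine again forces linear fusion.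

Step 6. Iodine–magnesium exchange between the aryl Grignard reagent and the doubly oxygen-flanked C–I bond may compete, or the addition between two ortho-substituted partners may stall. The fallback sets out from 10 and 13 and comes back at 14; it brings the iodine in only after the C–C bond is made. 10 is protected (NaH, MOMCl, DMF) to 2,4-bis(methoxymethoxy)benzaldehyde F2. Addition of 13 should give the iodine-free carbinol F3. n-BuLi (2.2 equiv, THF, 0 °C) forms the alkoxide and, by cooperative directed ortho-metalation, lithiates the carbon between the two OMOM groups to give the dilithio species F4. Quenching with I2 at −78 °C gives 14.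

Step 4. Positional control may erode through attack at C5, di-iodination, or acid-promoted migration of iodine away from the carbon between the oxygens. That would place the blocking atom wrongly. The fallback does not start from 10: bought 2-iodoresorcinol F5 takes its place, and the sequence comes back at 11. Vilsmeier–Haack formylation (POCl3, DMF, MeCN, −15 °C → rt) should precipitate the aryl iminium chloride F6, which is hydrolysed in warm water to 11. Positions 4 and 6 of F5 are equivalent, so the iodine can only end up between the two oxygens.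

**Further compounds**
F1 | step 10 | ortho-quinone methide from 16 and 3-methylbut-2-enal (not isolated) | CC(C)=CCc1c(O[Si](C(C)C)(C(C)C)C(C)C)cccc1C(=O)C1=CC(=CC=C(C)C)C(=O)C(I)=C1O
F2 | step 6 | 2,4-bis(methoxymethoxy)benzaldehyde | COCOc1ccc(C=O)c(OCOC)c1
F3 | step 6 | (±)-[2,4-bis(methoxymethoxy)phenyl][2-(3-methylbut-2-en-1-yl)-3-(triisopropylsilyloxy)phenyl]methanol | CC(C)=CCc1c(O[Si](C(C)C)(C(C)C)C(C)C)cccc1C(O)c1ccc(OCOC)cc1OCOC
F4 | step 6 | lithium alkoxide of F3 lithiated at ring-B C3 (not isolated) | CC(C)=CCc1c(O[Si](C(C)C)(C(C)C)C(C)C)cccc1C(O[Li])c1ccc(OCOC)c([Li])c1OCOC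
F5 | step 4 | 2-iodoresorcinol (bought) | Oc1cccc(O)c1I
F6 | step 4 | (2,4-dihydroxy-3-iodobenzylidene)dimethylammonium chloride | C[N+](C)=Cc1ccc(O)c(I)c1O.[Cl-]
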